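Assumption: atom labels C1–C15 follow germacrane numbering (C1 ketone, C2=C3 furanone alkene, C4=C5 ring alkene, C6 lactone carbinol, C8 ester carbinol, C10 quaternary carbon, C11–C13 methylene lactone, C14 methyl, C15 hydroxymethyl). The target SMILES reads 4Z,6R,7R,8S,10R.

## Retrosynthetic overview
1. Goyazensolide ⇒ allylic C15–H hydroxylation and O8 methacrylation of an 8-hydroxy-15-deoxy tricycle. No protecting group survives an isolation.
2. Key disconnection C6–C7. C7 is natively an electrophilic epoxide and acrylate β-carbon. It is reduced to the γ-terminus of a 2-(methoxycarbonyl)allylchromium, a homoenolate equivalent of the C12 ester, and attacks the equally electrophilic C6 enal carbon. C6 and C7 are set from C8.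
3. Furanone ⇒ C1–C2 acylation of the acetylide of (Z)-3-methylpent-2-en-4-yn-1-ol by a lactic acid dioxolanone, then O10→C3 5-endo-dig closure.
4. Vinyl epoxide arm ⇒ Shi epoxidation (C8) of a 2-carbomethoxy diene ⇒ hydroboration/Suzuki coupling (C7–C11) of a propargyl group ⇒ Seebach alkylation of the (S)-lactic acid acetal (C10).
5. Ring order: furanone (step 5), then the ten-membered carbocycle, then the γ-lactone (both in step 7).

## Route

Step 1
Reactants: 1 (S)-lactic acid; 2 pivalaldehyde (2,2-dimethylpropanal)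
Product: 3 (2S,5S)-2-tert-butyl-5-methyl-1,3-dioxolan-4-one (cis acetal)
Conditions: p-TsOH (cat), pentane, reflux, Dean–Stark; crystallise from pentane, −78 °C
Reagents that add atoms: none
Why: Acid-catalysed acetalisation (Seebach self-regeneration of stereocentres) keeps the lactic acid centre (future C10) and induces the cis acetal centre, and the minor trans isomer is removed by crystallisation.

Step 2
Reactants: 3 (2S,5S)-2-tert-butyl-5-methyl-1,3-dioxolan-4-one; 4 propargyl bromide (3-bromoprop-1-yne)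
Product: 5 (2S,5R)-2-tert-butyl-5-methyl-5-(prop-2-yn-1-yl)-1,3-dioxolan-4-one
Conditions: LiN(iPr)2, THF, −78 °C; then 4, −78→−30 °C
Reagents that add atoms: none
Why: In this Seebach enolate alkylation the planar lithium enolate is attacked by the reactive propargylic bromide on the face anti to the tert-butyl group, which sets quaternary C10 as R with overall retention.

Step 3
Reactants: 5 (2S,5R)-2-tert-butyl-5-methyl-5-(prop-2-yn-1-yl)-1,3-dioxolan-4-one; 6 methyl 2-bromoacrylate
Product: 8 methyl (3E)-5-[(2S,4R)-2-tert-butyl-4-methyl-5-oxo-1,3-dioxolan-4-yl]-2-methylidenepent-3-enoate (diene ester, used at once), via alkenylboronate 7 (not isolated)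
Conditions: pinacolborane, Cp2ZrHCl (10 mol %), Et3N (10 mol %), CH2Cl2, 40 °C; then 6, Pd(PPh3)4 (5 mol %), K3PO4, BHT, THF–H2O, 40 °C
Reagents that add atoms: none
Why: Zirconium-catalysed syn hydroboration of the terminal alkyne gives only the E-alkenylboronate, and the Suzuki–Miyaura coupling with the 2-bromoacrylate forms C7–C11 with retention of that geometry, so no stereocentre is touched.

Step 4
Reactants: 8 diene ester
Product: 9 methyl 2-[(2S,3S)-3-{[(2S,4R)-2-tert-butyl-4-methyl-5-oxo-1,3-dioxolan-4-yl]methyl}oxiran-2-yl]prop-2-enoate (vinyl epoxide, 7S,8S)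
Conditions: L-fructose-derived Shi ketone (30 mol %), KHSO5 (as Oxone, 2KHSO5·KHSO4·K2SO4), K2CO3, Bu4NHSO4 (cat), Na2B4O7/Na2(EDTA) buffer, MeCN–CH2(OMe)2–H2O, 0 °C
Reagents that add atoms: potassium peroxymonosulfate, [K+].[O-]S(=O)(=O)OO
Why: In the Shi asymmetric epoxidation the chiral dioxirane reacts only with the electron-richer trans C7=C8 alkene of the cross-conjugated diene (the 1,1-disubstituted acrylate alkene is electron-poor) through the spiro transition state, and the L-series ketone delivers the (S,S)-epoxide, which sets C8.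

Step 5
Reactants: 9 vinyl epoxide; 10 (2Z)-3-methylpent-2-en-4-yn-1-ol
Product: 14 methyl 2-[(2S,3S)-3-({(2R)-5-[(2Z)-4-hydroxybut-2-en-2-yl]-2-methyl-3-oxo-2,3-dihydrofuran-2-yl}methyl)oxiran-2-yl]prop-2-enoate (furanone alcohol), via silyl ether 11 (not isolated), via hydroxy-ynone 12 (not isolated), via silylated furanone 13 (not isolated)
Conditions: 10, n-BuLi (1.0 equiv), THF, −78 °C; Me3SiCl (1.0 equiv), −78→0 °C; n-BuLi (1.0 equiv), −78 °C; 9 (0.95 equiv), −78 °C, 1 h; t-BuOH (1 equiv), −78→−20 °C; AcOH, then THF–H2O, 0 °C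
Reagents that add atoms: none
Why: Acetylide acylation at the acylal-type dioxolanone carbonyl (far more electrophilic at −78 °C than the conjugated methyl ester or the epoxide) forms C1–C2 and expels pivalaldehyde, the freed C10 alkoxide closes on C3 by 5-endo-dig oxa-Michael addition (3(2H)-furanone synthesis from an alpha'-hydroxy ynone), the transient O6 silyl ether blocks the competing furan-forming attack of O6, and C10, C7 and C8 are untouched.

Step 6
Reactants: 14 furanone alcohol
Product: 15 methyl 2-[(2S,3S)-3-({(2R)-2-methyl-3-oxo-5-[(2Z)-4-oxobut-2-en-2-yl]-2,3-dihydrofuran-2-yl}methyl)oxiran-2-yl]prop-2-enoate (Z-enal, used at once)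
Conditions: MnO2 (activated, 15 equiv), CH2Cl2, 25 °C
Reagents that add atoms: none
Why: Heterogeneous MnO2 oxidation takes the only allylic alcohol to the aldehyde under neutral conditions that keep the Z alkene, the epoxide and all stereocentres.

Step 7
Reactants: 15 Z-enal
Product: 19 8-desacyl-15-deoxygoyazensolide (6R,7R,8S,10R; free C8 hydroxyl), via allylic bromide 16 (not isolated), via macrocyclic hydroxy ester 17 (not isolated), via silylated lactone 18 (not isolated)
Conditions: Me3SiBr (1.05 equiv), CH2Cl2, −78 °C, 15 min; solvent changed to THF; syringe pump (12 h) into CrCl2 (8 equiv), THF–DMF 9:1, 1 mM, 25→40 °C; then aq citric acid–THF, 25 °C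
Reagents that add atoms: none
Why: Proposed new method: Me3SiBr opens the 2-(oxiranyl)acrylate at its allylic terminus (the SN2 and SN2′ bromides converge) and leaves O8 as a poor silyloxy leaving group, two equivalents of divalent chromium then reduce C–Br to a 2-(methoxycarbonyl)allylchromium whose nucleophilic γ-terminus is C7, so that two natively electrophilic carbons (C7 and the C6 aldehyde carbon) are joined through a Zimmerman–Traxler chair in an intramolecular Nozaki–Hiyama–Kishi allylation (closest known types: chromium-mediated 2-(alkoxycarbonyl)allylation to alpha-methylene-gamma-butyrolactones, chromium polarity reversal of diene monoepoxides, and allylmetal closures of germacrane ten-membered rings); allylic 1,3-strain holds C8–H in the alkene plane so that the tethered aldehyde reaches C7 anti to OSiMe3 (7S in 17), the E-type allylchromium gives the anti C6/C7 pair (6R), only the trivalent-chromium C6 alkoxide is nucleophilic enough to close on the ester (trans 6,12-lactone rather than the 8,12-isomer), and the acidic work-up frees O8–H.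

Step 8
Reactants: 19 8-desacyl-15-deoxygoyazensolide; 20 methacrylic anhydride
Product: 21 15-deoxygoyazensolide
Conditions: Et3N, DMAP (cat), CH2Cl2, 0→25 °C
Reagents that add atoms: none
Why: DMAP-catalysed (Steglich-type) acylation of the only free hydroxyl leaves the C8–O bond intact, so 8S is retained.

Step 9
Reactants: 21 15-deoxygoyazensolide
Product: 22 goyazensolide
Conditions: SeO2 (0.5 equiv), t-BuOOH (3 equiv, decane), CH2Cl2, 25 °C
Reagents that add atoms: tert-butyl hydroperoxide, CC(C)(C)OO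
Why: In the Riley-type SeO2 allylic hydroxylation (ene reaction, then [2,3]-sigmatropic shift) the only allylic C–H on the more substituted end of the only non-acrylate trisubstituted alkene is C15–H, that methyl is trans to C6 as the E-rule demands, the alkene returns to C4=C5 with its ring-enforced Z geometry, and no stereocentre is affected.

## Compound list
1 | (S)-lactic acid | C[C@H](O)C(=O)O | starting material
2 | pivalaldehyde | CC(C)(C)C=O | starting material
3 | (2S,5S)-2-tert-butyl-5-methyl-1,3-dioxolan-4-one | C[C@@H]1O[C@H](C(C)(C)C)OC1=O | intermediate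
4 | propargyl bromide | C#CCBr | starting material
5 | (2S,5R)-2-tert-butyl-5-methyl-5-(prop-2-yn-1-yl)-1,3-dioxolan-4-one | C[C@]1(CC#C)O[C@H](C(C)(C)C)OC1=O | intermediate
6 | methyl 2-bromoacrylate | C=C(Br)C(=O)OC | starting material
7 | (2S,5R)-2-tert-butyl-5-methyl-5-[(2E)-3-(4,4,5,5-tetramethyl-1,3,2-dioxaborolan-2-yl)prop-2-en-1-yl]-1,3-dioxolan-4-one | C[C@]1(C/C=C/B2OC(C)(C)C(C)(C)O2)O[C@H](C(C)(C)C)OC1=O | intermediate
8 | methyl (3E)-5-[(2S,4R)-2-tert-butyl-4-methyl-5-oxo-1,3-dioxolan-4-yl]-2-methylidenepent-3-enoate | C[C@]1(C/C=C/C(=C)C(=O)OC)O[C@H](C(C)(C)C)OC1=O | intermediate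
9 | methyl 2-[(2S,3S)-3-{[(2S,4R)-2-tert-butyl-4-methyl-5-oxo-1,3-dioxolan-4-yl]methyl}oxiran-2-yl]prop-2-enoate | C[C@]1(C[C@@H]2O[C@H]2C(=C)C(=O)OC)O[C@H](C(C)(C)C)OC1=O | intermediate
10 | (2Z)-3-methylpent-2-en-4-yn-1-ol | C#C/C(C)=C\CO | starting material
11 | trimethyl{[(2Z)-3-methylpent-2-en-4-yn-1-yl]oxy}silane | C#C/C(C)=C\CO[Si](C)(C)C | intermediate
12 | methyl 2-[(2S,3S)-3-{(2R,6Z)-2-hydroxy-2,6-dimethyl-3-oxo-8-[(trimethylsilyl)oxy]oct-6-en-4-yn-1-yl}oxiran-2-yl]prop-2-enoate | C[C@@](O)(C[C@@H]1O[C@H]1C(=C)C(=O)OC)C(=O)C#C/C(C)=C\CO[Si](C)(C)C | intermediate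
13 | O6-trimethylsilyl ether of furanone alcohol 14 | C[C@]1(C[C@@H]2O[C@H]2C(=C)C(=O)OC)OC(=CC1=O)/C(C)=C\CO[Si](C)(C)C | intermediate
14 | methyl 2-[(2S,3S)-3-({(2R)-5-[(2Z)-4-hydroxybut-2-en-2-yl]-2-methyl-3-oxo-2,3-dihydrofuran-2-yl}methyl)oxiran-2-yl]prop-2-enoate | C[C@]1(C[C@@H]2O[C@H]2C(=C)C(=O)OC)OC(=CC1=O)/C(C)=C\CO | intermediate
15 | methyl 2-[(2S,3S)-3-({(2R)-2-methyl-3-oxo-5-[(2Z)-4-oxobut-2-en-2-yl]-2,3-dihydrofuran-2-yl}methyl)oxiran-2-yl]prop-2-enoate | C[C@]1(C[C@@H]2O[C@H]2C(=C)C(=O)OC)OC(=CC1=O)/C(C)=C\C=O | intermediate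
16 | methyl (2Z,4S)-2-(bromomethyl)-5-{(2R)-2-methyl-3-oxo-5-[(2Z)-4-oxobut-2-en-2-yl]-2,3-dihydrofuran-2-yl}-4-[(trimethylsilyl)oxy]pent-2-enoate (drawn as the primary bromide) | C[C@]1(C[C@H](O[Si](C)(C)C)/C=C(\CBr)C(=O)OC)OC(=CC1=O)/C(C)=C\C=O | intermediate
17 | ten-membered 6-hydroxy 12-methyl ester, 8-OSiMe3 (6R,7S,8S,10R; present as its chromium alkoxide) | C[Si](C)(C)O[C@H]1C[C@@]2(C)OC(=CC2=O)/C(C)=C\[C@@H](O)[C@@H]1C(=C)C(=O)OC | intermediate
18 | 8-O-trimethylsilyl-8-desacyl-15-deoxygoyazensolide | C[Si](C)(C)O[C@H]1C[C@@]2(C)OC(=CC2=O)/C(C)=C\[C@H]2OC(=O)C(=C)[C@H]12 | intermediate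
19 | 8-desacyl-15-deoxygoyazensolide (6R,7R,8S,10R) | O[C@H]1C[C@@]2(C)OC(=CC2=O)/C(C)=C\[C@H]2OC(=O)C(=C)[C@H]12 | intermediate
20 | methacrylic anhydride | C=C(C)C(=O)OC(=O)C(C)=C | starting material
21 | 15-deoxygoyazensolide | C=C(C)C(=O)O[C@H]1C[C@@]2(C)OC(=CC2=O)/C(C)=C\[C@H]2OC(=O)C(=C)[C@H]12 | intermediate
22 | goyazensolide | C=C(C)C(=O)O[C@H]1C[C@@]2(C)OC(=CC2=O)/C(CO)=C\[C@H]2OC(=O)C(=C)[C@H]12 | target

## Totals and risks
Total step count: 9. Longest linear sequence: 9 (1 → 22).

**Step 7.** Closure onto the rigid furanone may be too strained or may give the wrong C6/C7 pair. The fallback reverses the ring order, sets out from 12 and comes back at 19.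
- Compound 12 is intercepted by a cold AcOH quench and silylated (Et3SiOTf, 2,6-lutidine) to the triethylsilyl-protected ynone F1.
- Direct Swern oxidation of the primary Me3Si ether, which never frees O6, gives the ynone enal F2.
- Me3SiBr gives the ynone allylic bromide F3.
- CrCl2 at high dilution closes F3 on the linear, less strained ynone to the bis-silylated ten-membered ynone lactone F4.
- HF·pyridine strips both silyl groups to the dihydroxy ynone lactone F5.
- The C10 hydroxyl of F5 adds across the ring to C3 (transannular 5-endo-dig oxa-Michael addition) to give 19.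

**Step 5.** The organolithium may attack the epoxy-acrylate. The fallback removes that electrophile before the fragments are joined, sets out from 9 and comes back at 19.
- Compound 9 is opened with Et3SiCl and catalytic Bu4NCl to the allylic chloride silyl ether F6. This is a beta-substituted enoate with no epoxide.
- The acetylide of 11 is added and the product cyclised as in step 5 to the chloro furanone alcohol F7.
- MnO2 gives the chloro enal F8.
- CrCl2 with LiI closes the ring to the triethylsilyl-protected lactone F9.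
- HF·pyridine gives 19.

**Step 9.** The conjugated C4=C5 alkene may be too electron-poor for SeO2, or may over-oxidise. The fallback puts the oxygen on C5 first and then moves it, sets out from 21 and comes back at 22.
- Schenck ene photooxygenation (O2, tetraphenylporphyrin, visible light) abstracts hydrogen from the methyl geminal to the acyl-like furanone carbon. This gives the allylic hydroperoxide F10 as C5 epimers.
- PPh3 reduces F10 to the exocyclic-methylene alcohol F11.
- Ph3SiOReO3 (cat) catalyses 1,3-allylic transposition, which moves the hydroxyl to C15 and returns the alkene to the conjugated C4=C5 position, giving 22.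

## Further compounds
F1 | step 7 | triethylsilyl-protected ynone (O10-SiEt3, O6-SiMe3) | C[C@@](O[Si](CC)(CC)CC)(C[C@@H]1O[C@H]1C(=C)C(=O)OC)C(=O)C#C/C(C)=C\CO[Si](C)(C)C
F2 | step 7 | ynone enal (O10-SiEt3) | C[C@@](O[Si](CC)(CC)CC)(C[C@@H]1O[C@H]1C(=C)C(=O)OC)C(=O)C#C/C(C)=C\C=O
F3 | step 7 | ynone allylic bromide (O8-SiMe3, O10-SiEt3) | C[C@@](O[Si](CC)(CC)CC)(C[C@H](O[Si](C)(C)C)/C=C(\CBr)C(=O)OC)C(=O)C#C/C(C)=C\C=O
F4 | step 7 | bis-silylated ten-membered ynone lactone | C[Si](C)(C)O[C@H]1C[C@@](C)(O[Si](CC)(CC)CC)C(=O)C#C/C(C)=C\[C@H]2OC(=O)C(=C)[C@H]12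
F5 | step 7 | dihydroxy ynone lactone | O[C@H]1C[C@@](C)(O)C(=O)C#C/C(C)=C\[C@H]2OC(=O)C(=C)[C@H]12
F6 | step 5 | allylic chloride silyl ether on the dioxolanone | C[C@]1(C[C@H](O[Si](CC)(CC)CC)/C=C(\CCl)C(=O)OC)O[C@H](C(C)(C)C)OC1=O
F7 | step 5 | chloro furanone alcohol | C[C@]1(C[C@H](O[Si](CC)(CC)CC)/C=C(\CCl)C(=O)OC)OC(=CC1=O)/C(C)=C\CO
F8 | step 5 | chloro enal | C[C@]1(C[C@H](O[Si](CC)(CC)CC)/C=C(\CCl)C(=O)OC)OC(=CC1=O)/C(C)=C\C=O
F9 | step 5 | triethylsilyl-protected lactone | CC[Si](CC)(CC)O[C@H]1C[C@@]2(C)OC(=CC2=O)/C(C)=C\[C@H]2OC(=O)C(=C)[C@H]12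
F10 | step 9 | allylic hydroperoxide (C5 epimers, 4(15)-ene) | C=C(C)C(=O)O[C@H]1C[C@@]2(C)OC(=CC2=O)C(=C)C(OO)[C@H]2OC(=O)C(=C)[C@H]12
F11 | step 9 | exocyclic-methylene alcohol (C5 epimers) | C=C(C)C(=O)O[C@H]1C[C@@]2(C)OC(=CC2=O)C(=C)C(O)[C@H]2OC(=O)C(=C)[C@H]12
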